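## Structural features

The target is an isoflavan quinone: a chroman (benzo ring A fused to the dihydropyran ring C, atoms O1, C2, C3, C4, C4a, C8a) whose C3 carries a 2,3-dimethoxy-1,4-benzoquinone (ring B) through the quinone carbon C1′, next to the only vinylic CH. Ring A is fully differentiated: C5 is its only CH, C6 and C8 carry methoxy groups, C7 a free hydroxyl and C8a the ring oxygen, so four neighbouring carbons bear oxygen and the fifth substituent is the C4 methylene on C4a. C3 is the only stereocentre and is (S) by the order C2 > C1′ > C4 > H. It has no stereogenic neighbour, but its hydrogen is the γ-hydrogen of the C5′(=O)–C6′=C1′ enone, so base can erase it through quinone-methide tautomers once ring B is oxidised. The fragile groups are the quinone (bases, nucleophiles, reductants), the C7 phenol flanked by two methoxy groups (oxidants) and, in precursors, any tetra-oxygenated hydroquinone (air, azodicarboxylates). The real difficulty is telling the four contiguous oxygens of ring A apart (methyl on O6 and O8, hydrogen on O7, C2 on O1) while keeping C3 intact to the end. The key step exploits the C6–C7–C8–C8a run: these four oxygenated carbons are the four carbons of a squaric ester, C4a and C5 are the two carbons of a 1,1-disubstituted alkene, and C5–C6 is the bond that closes ring A.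

## Logic of the disconnections

30 from 29. The O–C(CH3)3 bond at C7 is cut. Keeping the only phenol masked until the last step means the oxidation that creates ring B meets no other oxidisable hydroxyl, and only acid touches the molecule once the quinone and its labile C3–H exist. The protecting group costs nothing extra, because it is in place from the squarate stage. The forward step must be an acidolysis mild enough for the quinone.

29 from 27 through 28. The two O–CH2Ph bonds of ring B are cut and the quinone is taken back to its hydroquinone. Ring B is then a plain tetraalkoxybenzene for the whole route, inert to enolates, organolithiums, heat and fluoride. The forward step needs a hydrogenolysis that spares the aryl tert-butyl ether and an oxidant that stops at the quinone.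

27 from 26. The O1–C2 bond of ring C is cut, opening the pyran to a phenol and a primary alcohol. C2 is a methylene, so the closure cannot touch C3, and the ring formed is six-membered. The demand is that the C8a hydroxyl is the only free phenol at that point.

26 from 25, and 25 from 24. Two O–Si bonds and the O–CH3 bond at C6 are cut. A thermolysis of the free carbinol would leave both C6–OH and C8a–OH free, an air-sensitive hydroquinone that an azodicarboxylate would dehydrogenate during pyran closure. In 24 the C8a oxygen is therefore already silylated, C6–OH is the only free hydroxyl and is methylated without competition. One fluoride step then frees the C8a phenol and the primary alcohol together. The demand is that the aryl silyl ether outlasts the carbonate of the methylation.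

24 from 21 through 22 and 23. The C5–C6 bond is cut and ring A is unravelled into a cyclobutenone and an alkene. This replaces a pentasubstituted benzene with four differentiated oxygens by a four-membered ring whose substituents are set in advance. The forward step needs the siloxy group to rotate outward in the ring opening, and the tert-butyl and silyl ethers to survive 110 °C.

21 from 15 and 18 through 19 and 20. The C4a–C8a bond (alkenyl carbon to carbinol carbon) and the carbinol O–Si bond are cut. This is the convergent point: the chiral vinyl bromide and the four-carbon unit are made separately. The demand is regiocontrol: the alkenyllithium must attack the carbonyl next to the methoxy-bearing carbon of 18, so that methoxy ends at C8 and tert-butoxy at C7.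

18 from 17, and 17 from 16. The O–C(CH3)3 bond and then one O–CH3 bond of a symmetric squarate are cut. Mono-hydrolysis is self-limiting, so the two oxygens are differentiated in two steps. The demand is a tert-butylation that tolerates a strongly acidic hydroxyl.

15 from 14, and 14 from 13. An O–Si bond and the exocyclic acyl–N bond are cut. The auxiliary is exchanged for a protected hydroxymethyl group that later becomes C2. The reduction must not epimerise the α-aryl centre or touch the vinyl bromide.

13 from 10 and 11 through 12. The C3–C4 bond is cut, which sets the only stereocentre by alkylation of a chiral imide enolate with an allylic bromide. The vinylic bromine of 11 is the handle for step 12. The demand is facial control by the auxiliary and no epimerisation of the acidic α-aryl position.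

10 from 7 and 8 through 9. The N–acyl bond is cut, which separates the auxiliary from the arylacetic acid.

7 from 6, and 6 from 5. The ester O-alkyl bond and then the aryl–CH2 bond (C1′ to the future C3) are cut. A two-carbon ester enolate equivalent is coupled to an aryl bromide. The demand is oxidative addition to an electron-rich, ortho-alkoxy bromide.

5 from 4, 4 from 2 through 3, and 2 from 1. The C–Br bond, the two O–benzyl bonds and the para C=O of the quinone are cut in turn. The symmetric intermediate 4 has two equivalent free positions, so the bromination has no regiochemical issue.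

## Other disconnections considered

Alternative 1: The cut runs through ring B. The C1′–C2′ bond and the whole quinone ring are traced back to the 4-alkynyl-4-hydroxy-2,3-dimethoxycyclobutenone A2, the adduct of the lithium acetylide of (3S)-7-(benzyloxy)-3-ethynyl-6,8-dimethoxychromane A1 with 16.
- Forward step: heating A2 would open the four-membered ring to an enynylketene. The ketene carbon would bond to the alkyne carbon that carries the chroman, the diradical would take up the hydroxyl hydrogen, and the 7-O-benzyl quinone A3 would appear directly at the quinone oxidation level (a Moore cyclisation).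
- In its favour: 16 is symmetric, so the addition has no regiochemical question. Ring B needs no protecting groups and no terminal oxidation. Alkyl-substituted alkynes are the class for which six-membered closure is normally preferred over the cyclopentenedione pathway.
- Against it here: ring A, the hard part of the molecule, would have to be assembled by stepwise arene chemistry before the key step. The stereocentre of A1 is propargylic and harder to set and keep than an α-aryl imide centre. The benzyl ether of A3 would have to be removed in the presence of the quinone.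
- Comparison: both plans use the same strain-release logic. Alternative 1 is the better plan on the regiochemistry of the squarate addition and on the handling of ring B. The chosen plan is the better one on ring A, where the squarate carbons land exactly on the four oxygenated positions, and on the robustness of C3. In step count the two should be about equal, with the effort moved from ring B to ring A.

Alternative 2: The cut is the aryl ether bond C8a–O1. The substrate would be the open-chain alcohol A5, (2S)-3-[4-(benzyloxy)-3,5-dimethoxyphenyl]-2-[3,4-dimethoxy-2,5-bis(pivaloyloxy)phenyl]propan-1-ol. It would come from auxiliary-controlled alkylation of a ring B arylacetyl imide with 2-(benzyloxy)-5-(bromomethyl)-1,3-dimethoxybenzene A4, followed by reduction.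
- Forward step: one-electron oxidation (anodic, photoredox or hypervalent iodine) would convert the syringyl ring into a radical cation. The primary hydroxyl would add to an ortho carbon, and loss of a second electron and a proton would give the isoflavan dipivalate A6.
- In its favour: ring A is bought with its 6-OMe/7-O/8-OMe pattern in place, the two ortho positions are equivalent, and no ring A oxygen has to be differentiated. On step economy and on the differentiation problem this is the better plan.
- Against it here: the carbon to be attacked is ortho to only one methoxy group and meta to the benzyloxy group. The tetra-oxygenated product should be easier to oxidise than the substrate. The benzylic C4–H bonds and ring B compete, hence the deactivating pivalates, which must later be removed with base or hydride before the quinone can be made. This kind of dehydrogenative C–O closure has not been shown on a 3,4,5-trioxygenated ring.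
- Comparison: equal on stereocontrol (the same enolate alkylation), better on step count and convergence, weaker on the certainty of the key bond formation. The open-shell oxidation has to be selective among several electron-rich sites, while the chosen plan relies on a thermal pericyclic cascade in which connectivity decides the outcome.

Alternative 3: Two bonds are cut at once, C4–C4a and C8a–O1. This separates the ring A aryl iodide A7, 2-(benzyloxy)-4-iodo-1,3-dimethoxybenzene, from the enantiopure bromo alcohol A8, (2S)-2-[2,5-bis(benzyloxy)-3,4-dimethoxyphenyl]-3-bromopropan-1-ol.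
- Forward step: under Pd(OAc)2, a phosphine, norbornene and carbonate base (a Catellani annulation), A7 would add oxidatively to zerovalent palladium. Norbornene insertion and C–H palladation would give a palladacycle that is alkylated at the ortho carbon by the bromide of A8. After norbornene extrusion, the tethered alkoxide would close the pyran ring at the ipso carbon to give the tri-O-benzyl isoflavan A9.
- In its favour: it is the most convergent of the four plans, makes two ring bonds in one operation, and uses a ring A partner that needs very few steps. The methoxy group ortho to iodine supplies the ortho substituent this catalysis requires. On convergence and step count it is the better plan, and on stereocontrol it is equal, because A8 would come from the same auxiliary chemistry.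
- Against it here: ipso termination by an aliphatic alkoxide has to beat β-hydride elimination from the palladium alkoxide. A8 can close to an oxetane or lose HBr under hot carbonate, since its stereocentre carries a benzylic hydrogen next to the reacting carbon. The electron-rich tri-oxygenated palladacycle must still accept a β-branched primary bromide.
- Comparison: alternative 3 is shorter if the annulation works on this substitution pattern. The chosen plan is longer but builds ring A by a step whose regiochemistry is fixed by the precursor, and it keeps the stereocentre two atoms away from every reacting centre after it is set.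

Key step: step 13

Remark on the chemistry: the carbinol carbon created in step 12 (in 20 and 21) forms as both epimers and is carried on as the mixture, because it becomes sp2 in step 13. Its configuration is therefore left open in the SMILES.

## Route

Step 1
Reactants: 1 2,3-dimethoxyphenol
Product: 2 2,3-dimethoxy-1,4-benzoquinone
Conditions: (KSO3)2NO (2.5 equiv), KH2PO4, H2O/acetone, 0 °C → rt
Reagents that add atoms: potassium nitrosodisulfonate, [K+].[K+].[O-]S(=O)(=O)N([O])S(=O)(=O)[O-]
Why: Teuber oxidation: the nitroxyl radical removes the phenolic hydrogen and a second equivalent delivers oxygen to the free para position, which should give the para-quinone because that position is open and electronically favoured.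

Step 2
Reactants: 2 2,3-dimethoxy-1,4-benzoquinone
Product: 4 1,4-bis(benzyloxy)-2,3-dimethoxybenzene, via 2,3-dimethoxyhydroquinone 3 (not isolated)
Conditions: Na2S2O4, H2O/EtOAc, rt; then BnBr, K2CO3, DMF, 60 °C (argon)
Reagents that add atoms: benzyl bromide, BrCc1ccccc1
Why: Dithionite reduction followed at once by double Williamson benzylation, so the electron-rich hydroquinone is never stored; benzyl ethers are chosen because hydrogenolysis returns the hydroquinone later without acid or base.

Step 3
Reactants: 4 1,4-bis(benzyloxy)-2,3-dimethoxybenzene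
Product: 5 1,4-bis(benzyloxy)-5-bromo-2,3-dimethoxybenzene
Conditions: NBS (1.0 equiv), MeCN, 0 °C, dark
Reagents that add atoms: N-bromosuccinimide, O=C1CCC(=O)N1Br
Why: Electrophilic aromatic bromination of a tetraalkoxybenzene; the two free positions are equivalent by symmetry, so one equivalent should give a single monobromide.

Step 4
Reactants: 5 1,4-bis(benzyloxy)-5-bromo-2,3-dimethoxybenzene
Product: 6 ethyl [2,5-bis(benzyloxy)-3,4-dimethoxyphenyl]acetate
Conditions: BrZnCH2CO2Et (1.5 equiv), Pd2(dba)3 (2 mol %), XPhos (8 mol %), THF, 65 °C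
Reagents that add atoms: ethyl (bromozincio)acetate, CCOC(=O)C[Zn]Br
Why: Negishi-type coupling of a Reformatsky reagent with an aryl bromide; the bulky biarylphosphine supports oxidative addition to the electron-rich ortho-alkoxy bromide, and the neutral zinc enolate leaves the benzyl ethers alone.

Step 5
Reactants: 6 ethyl [2,5-bis(benzyloxy)-3,4-dimethoxyphenyl]acetate
Product: 7 [2,5-bis(benzyloxy)-3,4-dimethoxyphenyl]acetic acid
Conditions: LiOH, THF/MeOH/H2O, rt; aq. HCl work-up
Reagents that add atoms: lithium hydroxide, [Li+].[OH-]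
Why: Ordinary saponification of an unhindered ethyl ester; the aryl ethers are inert to hydroxide.

Step 6
Reactants: 7 [2,5-bis(benzyloxy)-3,4-dimethoxyphenyl]acetic acid; 8 (4S)-4-benzyl-1,3-oxazolidin-2-one
Product: 10 (4S)-4-benzyl-3-{[2,5-bis(benzyloxy)-3,4-dimethoxyphenyl]acetyl}-1,3-oxazolidin-2-one, via mixed pivalic anhydride 9 (not isolated)
Conditions: t-BuCOCl, Et3N, THF, −20 °C; then LiCl, 8, −20 °C → rt
Reagents that add atoms: pivaloyl chloride, CC(C)(C)C(=O)Cl (its atoms stay only in 9)
Why: N-acylation of the oxazolidinone through the mixed pivalic anhydride with LiCl activation; the nucleophile attacks the less hindered arylacetyl carbonyl of 9.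

Step 7
Reactants: 10 (4S)-4-benzyl-3-{[2,5-bis(benzyloxy)-3,4-dimethoxyphenyl]acetyl}-1,3-oxazolidin-2-one; 11 2,3-dibromopropene
Product: 13 (4S)-4-benzyl-3-{(2S)-2-[2,5-bis(benzyloxy)-3,4-dimethoxyphenyl]-4-bromopent-4-enoyl}-1,3-oxazolidin-2-one, via sodium enolate 12 (not isolated)
Conditions: NaN(SiMe3)2 (1.05 equiv), THF, −78 °C; then 11 (3 equiv), −78 → −45 °C
Reagents that add atoms: sodium bis(trimethylsilyl)amide, [Na+].C[Si](C)(C)[N-][Si](C)(C)C (sodium stays only in 12)
Why: Evans alkylation: the chelated sodium (Z)-enolate is shielded on one face by the benzyl group of the auxiliary, so the allylic bromide should enter from the opposite face and set the future C3 as (S); only the allylic C–Br bond of 11 is displaced, and the low temperature and near-stoichiometric base guard the acidic α-aryl centre against epimerisation.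

Step 8
Reactants: 13 (4S)-4-benzyl-3-{(2S)-2-[2,5-bis(benzyloxy)-3,4-dimethoxyphenyl]-4-bromopent-4-enoyl}-1,3-oxazolidin-2-one
Product: 14 (2S)-2-[2,5-bis(benzyloxy)-3,4-dimethoxyphenyl]-4-bromopent-4-en-1-ol
Conditions: LiBH4, H2O (1 equiv), Et2O, 0 °C
Reagents that add atoms: none
Why: Reductive removal of the auxiliary by hydride attack at the exocyclic carbonyl; the medium is essentially non-basic, so the benzylic stereocentre should be retained, and vinyl bromide and benzyl ethers do not react with borohydride.

Step 9
Reactants: 14 (2S)-2-[2,5-bis(benzyloxy)-3,4-dimethoxyphenyl]-4-bromopent-4-en-1-ol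
Product: 15 {[(2S)-2-[2,5-bis(benzyloxy)-3,4-dimethoxyphenyl]-4-bromopent-4-en-1-yl]oxy}(tert-butyl)dimethylsilane
Conditions: TBSCl, imidazole, DMF, rt
Reagents that add atoms: tert-butyldimethylsilyl chloride, CC(C)(C)[Si](C)(C)Cl
Why: Standard silylation of a primary alcohol; the silyl ether tolerates t-BuLi and heat and is later removed together with the aryl silyl ether by one fluoride treatment.

Step 10
Reactants: 16 dimethyl squarate
Product: 17 3-hydroxy-4-methoxycyclobut-3-ene-1,2-dione
Conditions: NaOH (1.0 equiv), H2O/THF, 0 °C → rt; aq. HCl work-up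
Reagents that add atoms: sodium hydroxide, [Na+].[OH-]
Why: Addition–elimination of hydroxide at one vinylogous ester carbon; the reaction should stop after one exchange because the delocalised squarate monoanion is far less electrophilic than the diester.

Step 11
Reactants: 17 3-hydroxy-4-methoxycyclobut-3-ene-1,2-dione
Product: 18 3-tert-butoxy-4-methoxycyclobut-3-ene-1,2-dione
Conditions: t-BuOC(=NH)CCl3 (2.5 equiv), CH2Cl2/cyclohexane, rt
Reagents that add atoms: tert-butyl 2,2,2-trichloroacetimidate, CC(C)(C)OC(=N)C(Cl)(Cl)Cl
Why: O-tert-butylation of an acidic (vinylogous carboxylic) hydroxyl with the trichloroacetimidate: the substrate protonates the imidate and its anion captures the tert-butyl cation; alkylation at either of the two charge-bearing oxygens gives the same 1,2-dione.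

Step 12
Reactants: 15 {[(2S)-2-[2,5-bis(benzyloxy)-3,4-dimethoxyphenyl]-4-bromopent-4-en-1-yl]oxy}(tert-butyl)dimethylsilane; 18 3-tert-butoxy-4-methoxycyclobut-3-ene-1,2-dione
Product: 21 4-[(4S)-4-[2,5-bis(benzyloxy)-3,4-dimethoxyphenyl]-5-(tert-butyldimethylsilyloxy)pent-1-en-2-yl]-2-tert-butoxy-4-(tert-butyldimethylsilyloxy)-3-methoxycyclobut-2-en-1-one (both C4 epimers), via alkenyllithium 19 (not isolated), via lithium alkoxide 20 (not isolated)
Conditions: t-BuLi (2.0 equiv), THF, −78 °C; then added to 18 (1.2 equiv), THF, −78 °C; then TBSOTf (1.5 equiv), −78 → −20 °C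
Reagents that add atoms: tert-butyldimethylsilyl trifluoromethanesulfonate, CC(C)(C)[Si](C)(C)OS(=O)(=O)C(F)(F)F; tert-butyllithium, [Li]C(C)(C)C (lithium stays only in 19 and 20)
Why: Bromine–lithium exchange followed by 1,2-addition of the alkenyllithium to a squarate carbonyl and O-silylation of the alkoxide in the same flask; attack should prefer the carbonyl next to the methoxy-bearing carbon, which is the less shielded one and is the vinylogous ester of the twisted, weaker-donating tert-butoxy group, and the new carbinol centre forms without control, which does not matter.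

Step 13
Reactants: 21 4-[(4S)-4-[2,5-bis(benzyloxy)-3,4-dimethoxyphenyl]-5-(tert-butyldimethylsilyloxy)pent-1-en-2-yl]-2-tert-butoxy-4-(tert-butyldimethylsilyloxy)-3-methoxycyclobut-2-en-1-one
Product: 24 5-[(2S)-2-[2,5-bis(benzyloxy)-3,4-dimethoxyphenyl]-3-(tert-butyldimethylsilyloxy)propyl]-2-tert-butoxy-4-(tert-butyldimethylsilyloxy)-3-methoxyphenol, via dienylketene 22 (not isolated), via cyclohexadienone 23 (not isolated)
Conditions: PhMe (0.02 M, degassed), 110 °C, argon
Reagents that add atoms: none
Why: Heating opens the cyclobutenone by conrotatory 4π electrocyclic cleavage of the C1–C4 bond, and the siloxy donor on C4 rotates outward, which places the alkenyl group cis to the ketene in 22. Thermal disrotatory 6π electrocyclisation then joins the ketene carbon (future C6) to the terminal methylene (future C5) and closes ring A as a six-membered carbocycle, the cyclohexa-2,4-dienone 23, whose CH2–C=O unit enolises to the phenol 24. The closest known reaction type is the thermal rearrangement of squarate-derived 4-alkenyl-4-hydroxy- and 4-siloxycyclobutenones to hydroquinones and their mono-protected forms. No stereocentre is created: both carbinol epimers of 21 converge on the same arene, and C3 is a spectator separated from the reacting π system by a methylene group. The selectivity the step needs is the sense of rotation in the ring opening, which the strong outward preference of an oxygen donor secures; the substitution pattern then follows from the connectivity of 21, with methoxy next to the former carbinol carbon becoming C8–OMe and tert-butoxy next to the former carbonyl becoming C7–O-t-Bu. Because the carbinol oxygen is already silylated, the product has a single free hydroxyl (C6–OH) and is not an air-sensitive hydroquinone. Neutral, dilute, oxygen-free conditions at 110 °C are chosen so that the tert-butyl and silyl ethers survive and the ketene is not intercepted intermolecularly.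

Step 14
Reactants: 24 5-[(2S)-2-[2,5-bis(benzyloxy)-3,4-dimethoxyphenyl]-3-(tert-butyldimethylsilyloxy)propyl]-2-tert-butoxy-4-(tert-butyldimethylsilyloxy)-3-methoxyphenol
Product: 25 {[(2S)-2-[2,5-bis(benzyloxy)-3,4-dimethoxyphenyl]-3-[4-tert-butoxy-2-(tert-butyldimethylsilyloxy)-3,5-dimethoxyphenyl]propyl]oxy}(tert-butyl)dimethylsilane
Conditions: MeI, K2CO3, acetone, 50 °C (argon)
Reagents that add atoms: iodomethane, CI
Why: Williamson methylation of the only free hydroxyl (C6–OH); the C8a oxygen is held as a hindered aryl silyl ether and the C7 oxygen as a tert-butyl ether, so no other oxygen can be alkylated.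

Step 15
Reactants: 25 {[(2S)-2-[2,5-bis(benzyloxy)-3,4-dimethoxyphenyl]-3-[4-tert-butoxy-2-(tert-butyldimethylsilyloxy)-3,5-dimethoxyphenyl]propyl]oxy}(tert-butyl)dimethylsilane
Product: 26 (2S)-2-[2,5-bis(benzyloxy)-3,4-dimethoxyphenyl]-3-(4-tert-butoxy-2-hydroxy-3,5-dimethoxyphenyl)propan-1-ol
Conditions: n-Bu4NF, AcOH, THF, 0 °C → rt
Reagents that add atoms: none
Why: Fluoride cleaves the aryl and the primary silyl ether in one operation; acetic acid buffers the electron-rich phenoxide, and the tert-butyl and benzyl ethers are inert to fluoride.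

Step 16
Reactants: 26 (2S)-2-[2,5-bis(benzyloxy)-3,4-dimethoxyphenyl]-3-(4-tert-butoxy-2-hydroxy-3,5-dimethoxyphenyl)propan-1-ol
Product: 27 (3S)-3-[2,5-bis(benzyloxy)-3,4-dimethoxyphenyl]-7-tert-butoxy-6,8-dimethoxychromane
Conditions: PPh3, DIAD, THF (0.02 M), 0 °C → rt
Reagents that add atoms: none
Why: Mitsunobu etherification: the primary alcohol is activated as its alkoxyphosphonium ion and displaced by the C8a phenol in a 6-exo-tet closure; C3 is not the reacting carbon and keeps its configuration, and the substrate is a simple phenol, not a hydroquinone, so the azodicarboxylate has nothing to oxidise.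

Step 17
Reactants: 27 (3S)-3-[2,5-bis(benzyloxy)-3,4-dimethoxyphenyl]-7-tert-butoxy-6,8-dimethoxychromane
Product: 29 5-[(3S)-7-tert-butoxy-6,8-dimethoxychroman-3-yl]-2,3-dimethoxycyclohexa-2,5-diene-1,4-dione, via hydroquinone 28 (not isolated)
Conditions: H2 (1 atm), 10% Pd/C, EtOAc, rt; filtration under argon; then Ag2O, EtOAc, rt
Reagents that add atoms: none
Why: Hydrogenolysis of the two aryl benzyl ethers followed by dehydrogenation of the hydroquinone with Ag2O; the aryl tert-butyl ether is inert to both, and because the C7 oxygen is still masked, ring B is the only oxidisable site.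

Step 18
Reactants: 29 5-[(3S)-7-tert-butoxy-6,8-dimethoxychroman-3-yl]-2,3-dimethoxycyclohexa-2,5-diene-1,4-dione
Product: 30 5-[(3S)-7-hydroxy-6,8-dimethoxychroman-3-yl]-2,3-dimethoxycyclohexa-2,5-diene-1,4-dione
Conditions: CF3CO2H/CH2Cl2 (1:4), 0 °C
Reagents that add atoms: none
Why: Acidolysis of the aryl tert-butyl ether with loss of isobutene; quinones tolerate cold trifluoroacetic acid, and because no base is used after ring B is oxidised, the γ-hydrogen at C3 cannot be removed.

## Compound list

1 | 2,3-dimethoxyphenol | COc1cccc(O)c1OC | starting material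
2 | 2,3-dimethoxy-1,4-benzoquinone | COC1=C(OC)C(=O)C=CC1=O | intermediate
3 | 2,3-dimethoxybenzene-1,4-diol | COc1c(O)ccc(O)c1OC | intermediate (not isolated)
4 | 1,4-bis(benzyloxy)-2,3-dimethoxybenzene | COc1c(OCc2ccccc2)ccc(OCc2ccccc2)c1OC | intermediate
5 | 1,4-bis(benzyloxy)-5-bromo-2,3-dimethoxybenzene | COc1c(OC)c(OCc2ccccc2)c(Br)cc1OCc1ccccc1 | intermediate
6 | ethyl [2,5-bis(benzyloxy)-3,4-dimethoxyphenyl]acetate | CCOC(=O)Cc1cc(OCc2ccccc2)c(OC)c(OC)c1OCc1ccccc1 | intermediate
7 | [2,5-bis(benzyloxy)-3,4-dimethoxyphenyl]acetic acid | OC(=O)Cc1cc(OCc2ccccc2)c(OC)c(OC)c1OCc1ccccc1 | intermediate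
8 | (4S)-4-benzyl-1,3-oxazolidin-2-one | O=C1OC[C@H](Cc2ccccc2)N1 | starting material
9 | [2,5-bis(benzyloxy)-3,4-dimethoxyphenyl]acetic pivalic anhydride | CC(C)(C)C(=O)OC(=O)Cc1cc(OCc2ccccc2)c(OC)c(OC)c1OCc1ccccc1 | intermediate (not isolated)
10 | (4S)-4-benzyl-3-{[2,5-bis(benzyloxy)-3,4-dimethoxyphenyl]acetyl}-1,3-oxazolidin-2-one | O=C1OC[C@H](Cc2ccccc2)N1C(=O)Cc1cc(OCc2ccccc2)c(OC)c(OC)c1OCc1ccccc1 | intermediate
11 | 2,3-dibromopropene | BrCC(Br)=C | starting material
12 | sodium (Z)-enolate of 10 | [Na+].[O-]/C(=C\c1cc(OCc2ccccc2)c(OC)c(OC)c1OCc1ccccc1)N1[C@@H](Cc2ccccc2)COC1=O | intermediate (not isolated)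
13 | (4S)-4-benzyl-3-{(2S)-2-[2,5-bis(benzyloxy)-3,4-dimethoxyphenyl]-4-bromopent-4-enoyl}-1,3-oxazolidin-2-one | COc1c(OC)c(OCc2ccccc2)c(cc1OCc1ccccc1)[C@H](CC(Br)=C)C(=O)N1[C@@H](Cc2ccccc2)COC1=O | intermediate
14 | (2S)-2-[2,5-bis(benzyloxy)-3,4-dimethoxyphenyl]-4-bromopent-4-en-1-ol | COc1c(OC)c(OCc2ccccc2)c(cc1OCc1ccccc1)[C@H](CC(Br)=C)CO | intermediate
15 | {[(2S)-2-[2,5-bis(benzyloxy)-3,4-dimethoxyphenyl]-4-bromopent-4-en-1-yl]oxy}(tert-butyl)dimethylsilane | COc1c(OC)c(OCc2ccccc2)c(cc1OCc1ccccc1)[C@H](CC(Br)=C)CO[Si](C)(C)C(C)(C)C | intermediate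
16 | dimethyl squarate (3,4-dimethoxycyclobut-3-ene-1,2-dione) | COC1=C(OC)C(=O)C1=O | starting material
17 | 3-hydroxy-4-methoxycyclobut-3-ene-1,2-dione | COC1=C(O)C(=O)C1=O | intermediate
18 | 3-tert-butoxy-4-methoxycyclobut-3-ene-1,2-dione | COC1=C(OC(C)(C)C)C(=O)C1=O | intermediate
19 | [(4S)-4-[2,5-bis(benzyloxy)-3,4-dimethoxyphenyl]-5-(tert-butyldimethylsilyloxy)pent-1-en-2-yl]lithium | COc1c(OC)c(OCc2ccccc2)c(cc1OCc1ccccc1)[C@H](CC([Li])=C)CO[Si](C)(C)C(C)(C)C | intermediate (not isolated)
20 | lithium alkoxide of the squarate adduct: lithium 1-[(4S)-4-[2,5-bis(benzyloxy)-3,4-dimethoxyphenyl]-5-(tert-butyldimethylsilyloxy)pent-1-en-2-yl]-3-tert-butoxy-2-methoxy-4-oxocyclobut-2-en-1-olate (both carbinol epimers) | [Li+].COc1c(OC)c(OCc2ccccc2)c(cc1OCc1ccccc1)[C@H](CC(=C)C1([O-])C(OC)=C(OC(C)(C)C)C1=O)CO[Si](C)(C)C(C)(C)C | intermediate (not isolated)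
21 | 4-[(4S)-4-[2,5-bis(benzyloxy)-3,4-dimethoxyphenyl]-5-(tert-butyldimethylsilyloxy)pent-1-en-2-yl]-2-tert-butoxy-4-(tert-butyldimethylsilyloxy)-3-methoxycyclobut-2-en-1-one (both C4 epimers) | COc1c(OC)c(OCc2ccccc2)c(cc1OCc1ccccc1)[C@H](CC(=C)C1(O[Si](C)(C)C(C)(C)C)C(OC)=C(OC(C)(C)C)C1=O)CO[Si](C)(C)C(C)(C)C | intermediate
22 | dienylketene: (3Z,7S)-7-[2,5-bis(benzyloxy)-3,4-dimethoxyphenyl]-2-tert-butoxy-4,8-bis(tert-butyldimethylsilyloxy)-3-methoxy-5-methylideneocta-1,3-dien-1-one | COc1c(OC)c(OCc2ccccc2)c(cc1OCc1ccccc1)[C@H](CC(=C)/C(O[Si](C)(C)C(C)(C)C)=C(/OC)C(OC(C)(C)C)=C=O)CO[Si](C)(C)C(C)(C)C | intermediate (not isolated)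
23 | 5-[(2S)-2-[2,5-bis(benzyloxy)-3,4-dimethoxyphenyl]-3-(tert-butyldimethylsilyloxy)propyl]-2-tert-butoxy-4-(tert-butyldimethylsilyloxy)-3-methoxycyclohexa-2,4-dien-1-one | COc1c(OC)c(OCc2ccccc2)c(cc1OCc1ccccc1)[C@H](CC1=C(O[Si](C)(C)C(C)(C)C)C(OC)=C(OC(C)(C)C)C(=O)C1)CO[Si](C)(C)C(C)(C)C | intermediate (not isolated)
24 | 5-[(2S)-2-[2,5-bis(benzyloxy)-3,4-dimethoxyphenyl]-3-(tert-butyldimethylsilyloxy)propyl]-2-tert-butoxy-4-(tert-butyldimethylsilyloxy)-3-methoxyphenol | COc1c(OC)c(OCc2ccccc2)c(cc1OCc1ccccc1)[C@H](Cc1cc(O)c(OC(C)(C)C)c(OC)c1O[Si](C)(C)C(C)(C)C)CO[Si](C)(C)C(C)(C)C | intermediate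
25 | {[(2S)-2-[2,5-bis(benzyloxy)-3,4-dimethoxyphenyl]-3-[4-tert-butoxy-2-(tert-butyldimethylsilyloxy)-3,5-dimethoxyphenyl]propyl]oxy}(tert-butyl)dimethylsilane | COc1c(OC)c(OCc2ccccc2)c(cc1OCc1ccccc1)[C@H](Cc1cc(OC)c(OC(C)(C)C)c(OC)c1O[Si](C)(C)C(C)(C)C)CO[Si](C)(C)C(C)(C)C | intermediate
26 | (2S)-2-[2,5-bis(benzyloxy)-3,4-dimethoxyphenyl]-3-(4-tert-butoxy-2-hydroxy-3,5-dimethoxyphenyl)propan-1-ol | COc1c(OC)c(OCc2ccccc2)c(cc1OCc1ccccc1)[C@H](Cc1cc(OC)c(OC(C)(C)C)c(OC)c1O)CO | intermediate
27 | (3S)-3-[2,5-bis(benzyloxy)-3,4-dimethoxyphenyl]-7-tert-butoxy-6,8-dimethoxychromane | COc1c(OC)c(OCc2ccccc2)c(cc1OCc1ccccc1)[C@H]1COc2c(cc(OC)c(OC(C)(C)C)c2OC)C1 | intermediate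
28 | 2-[(3S)-7-tert-butoxy-6,8-dimethoxychroman-3-yl]-5,6-dimethoxybenzene-1,4-diol | COc1c(OC)c(O)c(cc1O)[C@H]1COc2c(cc(OC)c(OC(C)(C)C)c2OC)C1 | intermediate (not isolated)
29 | 5-[(3S)-7-tert-butoxy-6,8-dimethoxychroman-3-yl]-2,3-dimethoxycyclohexa-2,5-diene-1,4-dione | COC1=C(OC)C(=O)C([C@H]2COc3c(cc(OC)c(OC(C)(C)C)c3OC)C2)=CC1=O | intermediate
30 | 5-[(3S)-7-hydroxy-6,8-dimethoxychroman-3-yl]-2,3-dimethoxycyclohexa-2,5-diene-1,4-dione | COC1=C(OC)C(=O)C([C@H]2COc3c(cc(OC)c(O)c3OC)C2)=CC1=O | target

## Step count and least certain steps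

Total: 18 steps. Longest linear sequence: 16 steps (steps 1–9, then 12–18). The squarate branch (steps 10 and 11) joins at step 12.

Step 13 (key step). The most likely failure is loss of the C7 tert-butyl group as isobutene during the thermolysis. The phenol formed in the same step is a proton source at 110 °C, and a second free hydroxyl would destroy the differentiation of the ring A oxygens. Interception of the ketene by the product phenol at too high a concentration is less likely. The fallback abandons the squarate construction of ring A for stepwise arene chemistry; it sets out from 10 and returns at 30. Commercial 4-(benzyloxy)-3,5-dimethoxybenzaldehyde F1 is brominated ortho to the formyl group (NBS) to 4-(benzyloxy)-2-bromo-3,5-dimethoxybenzaldehyde F2. This is reduced (NaBH4) to [4-(benzyloxy)-2-bromo-3,5-dimethoxyphenyl]methanol F3 and converted (PBr3) into 2-(benzyloxy)-4-bromo-5-(bromomethyl)-1,3-dimethoxybenzene F4. Enolate 12, made from 10 as in step 7, is alkylated with F4 to give (4S)-4-benzyl-3-{(2S)-2-[2,5-bis(benzyloxy)-3,4-dimethoxyphenyl]-3-[4-(benzyloxy)-2-bromo-3,5-dimethoxyphenyl]propanoyl}-1,3-oxazolidin-2-one F5, with the same facial control. LiBH4 gives (2S)-2-[2,5-bis(benzyloxy)-3,4-dimethoxyphenyl]-3-[4-(benzyloxy)-2-bromo-3,5-dimethoxyphenyl]propan-1-ol F6. Intramolecular palladium-catalysed etherification of the aryl bromide by the primary alcohol (Pd(OAc)2, a di-tert-butylbiarylphosphine, Cs2CO3, toluene, 80 °C) closes the pyran ring to (3S)-7-(benzyloxy)-3-[2,5-bis(benzyloxy)-3,4-dimethoxyphenyl]-6,8-dimethoxychromane F7, the same compound as A9. Hydrogenolysis to 2-[(3S)-7-hydroxy-6,8-dimethoxychroman-3-yl]-5,6-dimethoxybenzene-1,4-diol F8 and oxidation with one equivalent of Ag2O, as in step 17, give 30.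

Step 12. The most likely failure is insufficient discrimination between the two carbonyl groups of 18. Attack next to the tert-butoxy-bearing carbon would exchange the ether groups of C7 and C8, and this selectivity rests on steric and conformational arguments only. Double addition at a local excess of 19 is a second risk. The fallback fixes the regiochemistry by construction; it sets out from 15 and returns at 21. Alkenyllithium 19 is added to commercial 3,4-di-tert-butoxycyclobut-3-ene-1,2-dione F9, whose two carbonyl groups are equivalent. The lithium alkoxide of the adduct F10 is silylated in the flask (TBSOTf) to the 2,3-di-tert-butoxy-4-(tert-butyldimethylsilyloxy)cyclobutenone F11. Brief treatment with CF3CO2H in CH2Cl2 at 0 °C should cleave only the tert-butyl group of the vinylogous ester at C3, giving the 2-tert-butoxy-3-hydroxycyclobutenone F12. In F12 the two oxygen-bearing carbons C1 and C3 are equivalent, so O-methylation with Me3SiCHN2 at either oxygen gives 21 and no regioisomer.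

Step 11. The most likely failure is acid-driven decomposition: 17 is acidic enough to turn the imidate into isobutene before the alkyl group is transferred, and to strip the tert-butyl group from 18 again. The fallback replaces acid-promoted transfer by alkylation of a salt under neutral conditions; it sets out from 17 and returns at 18. Ag2O in water converts 17 into silver 2-methoxy-3,4-dioxocyclobut-1-en-1-olate F13, which is stirred with tert-butyl bromide in diethyl ether in the dark.

Step 14. The most likely failure is carbonate- or phenoxide-induced loss of the aryl silyl ether at C8a, which would open that oxygen to methylation. Slow methylation of the C6 hydroxyl next to the bulky tert-butoxy group would give this side process more time. The fallback methylates only after ring C is closed, when no silyl ether is left; it sets out from 24 and returns at 27. Pyridinium p-toluenesulfonate in methanol removes only the primary silyl ether to give (2S)-2-[2,5-bis(benzyloxy)-3,4-dimethoxyphenyl]-3-[4-tert-butoxy-2-(tert-butyldimethylsilyloxy)-5-hydroxy-3-methoxyphenyl]propan-1-ol F14. Iodine, PPh3 and imidazole give 5-[(2S)-2-[2,5-bis(benzyloxy)-3,4-dimethoxyphenyl]-3-iodopropyl]-2-tert-butoxy-4-(tert-butyldimethylsilyloxy)-3-methoxyphenol F15. CsF in DMF removes the silyl group from the C8a oxygen, and the liberated phenoxide displaces the iodide to give (3S)-3-[2,5-bis(benzyloxy)-3,4-dimethoxyphenyl]-7-tert-butoxy-8-methoxychroman-6-ol F16. MeI and K2CO3 then give 27.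

## Further compounds

F1 | step 13 | 4-(benzyloxy)-3,5-dimethoxybenzaldehyde | COc1cc(C=O)cc(OC)c1OCc1ccccc1
F2 | step 13 | 4-(benzyloxy)-2-bromo-3,5-dimethoxybenzaldehyde | COc1cc(C=O)c(Br)c(OC)c1OCc1ccccc1
F3 | step 13 | [4-(benzyloxy)-2-bromo-3,5-dimethoxyphenyl]methanol | COc1cc(CO)c(Br)c(OC)c1OCc1ccccc1
F4 | step 13 | 2-(benzyloxy)-4-bromo-5-(bromomethyl)-1,3-dimethoxybenzene | COc1cc(CBr)c(Br)c(OC)c1OCc1ccccc1
F5 | step 13 | (4S)-4-benzyl-3-{(2S)-2-[2,5-bis(benzyloxy)-3,4-dimethoxyphenyl]-3-[4-(benzyloxy)-2-bromo-3,5-dimethoxyphenyl]propanoyl}-1,3-oxazolidin-2-one | COc1c(OC)c(OCc2ccccc2)c(cc1OCc1ccccc1)[C@H](Cc1cc(OC)c(OCc2ccccc2)c(OC)c1Br)C(=O)N1[C@@H](Cc2ccccc2)COC1=O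
F6 | step 13 | (2S)-2-[2,5-bis(benzyloxy)-3,4-dimethoxyphenyl]-3-[4-(benzyloxy)-2-bromo-3,5-dimethoxyphenyl]propan-1-ol | COc1c(OC)c(OCc2ccccc2)c(cc1OCc1ccccc1)[C@H](Cc1cc(OC)c(OCc2ccccc2)c(OC)c1Br)CO
F7 | step 13 | (3S)-7-(benzyloxy)-3-[2,5-bis(benzyloxy)-3,4-dimethoxyphenyl]-6,8-dimethoxychromane | COc1c(OC)c(OCc2ccccc2)c(cc1OCc1ccccc1)[C@H]1COc2c(cc(OC)c(OCc3ccccc3)c2OC)C1
F8 | step 13 | 2-[(3S)-7-hydroxy-6,8-dimethoxychroman-3-yl]-5,6-dimethoxybenzene-1,4-diol | COc1c(OC)c(O)c(cc1O)[C@H]1COc2c(cc(OC)c(O)c2OC)C1
F9 | step 12 | 3,4-di-tert-butoxycyclobut-3-ene-1,2-dione | CC(C)(C)OC1=C(OC(C)(C)C)C(=O)C1=O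
F10 | step 12 | lithium 1-[(4S)-4-[2,5-bis(benzyloxy)-3,4-dimethoxyphenyl]-5-(tert-butyldimethylsilyloxy)pent-1-en-2-yl]-2,3-di-tert-butoxy-4-oxocyclobut-2-en-1-olate (both carbinol epimers) | [Li+].COc1c(OC)c(OCc2ccccc2)c(cc1OCc1ccccc1)[C@H](CC(=C)C1([O-])C(OC(C)(C)C)=C(OC(C)(C)C)C1=O)CO[Si](C)(C)C(C)(C)C
F11 | step 12 | 4-[(4S)-4-[2,5-bis(benzyloxy)-3,4-dimethoxyphenyl]-5-(tert-butyldimethylsilyloxy)pent-1-en-2-yl]-2,3-di-tert-butoxy-4-(tert-butyldimethylsilyloxy)cyclobut-2-en-1-one (both C4 epimers) | COc1c(OC)c(OCc2ccccc2)c(cc1OCc1ccccc1)[C@H](CC(=C)C1(O[Si](C)(C)C(C)(C)C)C(OC(C)(C)C)=C(OC(C)(C)C)C1=O)CO[Si](C)(C)C(C)(C)C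
F12 | step 12 | 4-[(4S)-4-[2,5-bis(benzyloxy)-3,4-dimethoxyphenyl]-5-(tert-butyldimethylsilyloxy)pent-1-en-2-yl]-2-tert-butoxy-4-(tert-butyldimethylsilyloxy)-3-hydroxycyclobut-2-en-1-one (both C4 epimers) | COc1c(OC)c(OCc2ccccc2)c(cc1OCc1ccccc1)[C@H](CC(=C)C1(O[Si](C)(C)C(C)(C)C)C(O)=C(OC(C)(C)C)C1=O)CO[Si](C)(C)C(C)(C)C
F13 | step 11 | silver 2-methoxy-3,4-dioxocyclobut-1-en-1-olate | [Ag+].COC1=C([O-])C(=O)C1=O
F14 | step 14 | (2S)-2-[2,5-bis(benzyloxy)-3,4-dimethoxyphenyl]-3-[4-tert-butoxy-2-(tert-butyldimethylsilyloxy)-5-hydroxy-3-methoxyphenyl]propan-1-ol | COc1c(OC)c(OCc2ccccc2)c(cc1OCc1ccccc1)[C@H](Cc1cc(O)c(OC(C)(C)C)c(OC)c1O[Si](C)(C)C(C)(C)C)CO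
F15 | step 14 | 5-[(2S)-2-[2,5-bis(benzyloxy)-3,4-dimethoxyphenyl]-3-iodopropyl]-2-tert-butoxy-4-(tert-butyldimethylsilyloxy)-3-methoxyphenol | COc1c(OC)c(OCc2ccccc2)c(cc1OCc1ccccc1)[C@H](Cc1cc(O)c(OC(C)(C)C)c(OC)c1O[Si](C)(C)C(C)(C)C)CI
F16 | step 14 | (3S)-3-[2,5-bis(benzyloxy)-3,4-dimethoxyphenyl]-7-tert-butoxy-8-methoxychroman-6-ol | COc1c(OC)c(OCc2ccccc2)c(cc1OCc1ccccc1)[C@H]1COc2c(cc(O)c(OC(C)(C)C)c2OC)C1
A1 | alternative 1 | (3S)-7-(benzyloxy)-3-ethynyl-6,8-dimethoxychromane | C#C[C@H]1COc2c(cc(OC)c(OCc3ccccc3)c2OC)C1
A2 | alternative 1 | 4-{[(3S)-7-(benzyloxy)-6,8-dimethoxychroman-3-yl]ethynyl}-4-hydroxy-2,3-dimethoxycyclobut-2-en-1-one (both carbinol epimers) | COC1=C(OC)C(O)(C#C[C@H]2COc3c(cc(OC)c(OCc4ccccc4)c3OC)C2)C1=O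
A3 | alternative 1 | 5-[(3S)-7-(benzyloxy)-6,8-dimethoxychroman-3-yl]-2,3-dimethoxycyclohexa-2,5-diene-1,4-dione | COC1=C(OC)C(=O)C([C@H]2COc3c(cc(OC)c(OCc4ccccc4)c3OC)C2)=CC1=O
A4 | alternative 2 | 2-(benzyloxy)-5-(bromomethyl)-1,3-dimethoxybenzene | COc1cc(CBr)cc(OC)c1OCc1ccccc1
A5 | alternative 2 | (2S)-3-[4-(benzyloxy)-3,5-dimethoxyphenyl]-2-[3,4-dimethoxy-2,5-bis(pivaloyloxy)phenyl]propan-1-ol | COc1c(OC)c(OC(=O)C(C)(C)C)c(cc1OC(=O)C(C)(C)C)[C@H](Cc1cc(OC)c(OCc2ccccc2)c(OC)c1)CO
A6 | alternative 2 | 2-[(3S)-7-(benzyloxy)-6,8-dimethoxychroman-3-yl]-5,6-dimethoxy-1,4-phenylene bis(2,2-dimethylpropanoate) | COc1c(OC)c(OC(=O)C(C)(C)C)c(cc1OC(=O)C(C)(C)C)[C@H]2COc3c(cc(OC)c(OCc4ccccc4)c3OC)C2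
A7 | alternative 3 | 2-(benzyloxy)-4-iodo-1,3-dimethoxybenzene | COc1ccc(I)c(OC)c1OCc1ccccc1
A8 | alternative 3 | (2S)-2-[2,5-bis(benzyloxy)-3,4-dimethoxyphenyl]-3-bromopropan-1-ol | COc1c(OC)c(OCc2ccccc2)c(cc1OCc1ccccc1)[C@H](CBr)CO
A9 | alternative 3 | (3S)-7-(benzyloxy)-3-[2,5-bis(benzyloxy)-3,4-dimethoxyphenyl]-6,8-dimethoxychromane | COc1c(OC)c(OCc2ccccc2)c(cc1OCc3ccccc3)[C@H]4COc5c(cc(OC)c(OCc6ccccc6)c5OC)C4
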